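**Retrosynthetic overview**

1. Target 18 is cut at the methylene bridge: the ortho-quinone methide released from the chromene Mannich base 12 is joined in the last step to the C–H acidic carbon of the (S)-dienone 16.
2. 16 comes from the methyl acylphloroglucinol 14 by Pd-catalysed asymmetric dearomative prenylation, which sets the only stereocentre.
3. The 2H-pyran ring of 12 is not closed directly. It comes from one-carbon ring expansion of the five-membered ring (O1–C2–C3–C3a–C7a) of the 2-isopropenyl-2,3-dihydrobenzofuran 7, which is made from iodide 5 and isoprene after the hydroxyl para to the ketone is silylated.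
4. Enabling feature: in 7 the ring bond O1–C2 is an allylic aryl ether (C2 carries the isopropenyl group), O1 is a phenoxide stabilised by the isobutyryl group at C7, and C3 carries benzylic hydrogens. Palladium can therefore move O1 from C2 to the exocyclic alkene carbon, which becomes the gem-dimethyl carbon C2 of the pyran.
5. Ring order: the benzene rings are bought; dihydrofuran (step 4), then 2H-pyran (step 5); the cyclohexadienone by dearomatisation (step 9); the halves are joined in step 10.

Key step: step 5

Assumption: the β-triketone units are drawn as the enol tautomers of the target SMILES, and the (S,S) ligand in step 9 is taken to give the (S) centre (its antipode is used if the first run shows the opposite sense).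

**Step 1**
Reactants: 1 phloroglucinol; 2 isobutyryl chloride
Product: 3 1-(2,4,6-trihydroxyphenyl)-2-methylpropan-1-one
Conditions: AlCl3 (3.5 equiv), PhNO2/CH2Cl2, 0 to 45 °C; aq. HCl work-up
Reagents that add atoms: none
Why: Friedel–Crafts acylation of the electron-rich triol stops after one acylation because the ketone–AlCl3 complex deactivates the ring.

**Step 2**
Reactants: 3 1-(2,4,6-trihydroxyphenyl)-2-methylpropan-1-one
Product: 4 1-{2,6-dihydroxy-4-[(triisopropylsilyl)oxy]phenyl}-2-methylpropan-1-one
Conditions: TIPSCl (1.05 equiv), imidazole (1.1 equiv), DMF, 0 °C to rt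
Reagents that add atoms: triisopropylsilyl chloride, CC(C)[Si](Cl)(C(C)C)C(C)C
Why: Selective silylation: the hydroxyl para to the ketone is the only one not hydrogen-bonded to the carbonyl group and the least hindered, so the bulky silyl chloride should take it alone and leave the two equivalent chelated hydroxyls for the later ring closure.

**Step 3**
Reactants: 4 1-{2,6-dihydroxy-4-[(triisopropylsilyl)oxy]phenyl}-2-methylpropan-1-one
Product: 5 1-{2,6-dihydroxy-3-iodo-4-[(triisopropylsilyl)oxy]phenyl}-2-methylpropan-1-one
Conditions: NIS (1.0 equiv), CH2Cl2, −20 to 0 °C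
Reagents that add atoms: N-iodosuccinimide, O=C1CCC(=O)N1I
Why: Electrophilic aromatic iodination of an activated phenol; the two free ring positions are equivalent, so one equivalent of NIS should give a single mono-iodide.

**Step 4**
Reactants: 5 1-{2,6-dihydroxy-3-iodo-4-[(triisopropylsilyl)oxy]phenyl}-2-methylpropan-1-one; 6 isoprene
Product: 7 1-{6-hydroxy-2-(prop-1-en-2-yl)-4-[(triisopropylsilyl)oxy]-2,3-dihydro-1-benzofuran-7-yl}-2-methylpropan-1-one (racemic at C2)
Conditions: Pd(OAc)2 (5 mol %), NaHCO3 (3 equiv), n-Bu4NCl (1 equiv), isoprene (5 equiv), DMF, 70 °C, sealed tube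
Reagents that add atoms: none
Why: Larock heteroannulation of a 1,3-diene: aryl–Pd adds to the unsubstituted vinyl terminus of isoprene and the π-allyl complex is captured 5-exo by the only adjacent free phenoxide (the other neighbour is silylated); the new C2 centre is racemic and is erased in step 5.

**Step 5**
Reactants: 7 1-{6-hydroxy-2-(prop-1-en-2-yl)-4-[(triisopropylsilyl)oxy]-2,3-dihydro-1-benzofuran-7-yl}-2-methylpropan-1-one
Product: 9 1-{7-hydroxy-2,2-dimethyl-5-[(triisopropylsilyl)oxy]-2H-chromen-8-yl}-2-methylpropan-1-one, via dienylphenol 8 (not isolated)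
Conditions: Pd2(dba)3 (2.5 mol %), PPh3 (10 mol %), PhCO2H (10 mol %), toluene (0.02 M), 90 °C
Reagents that add atoms: none
Why: Proposed new method: Pd(0) ionises the allylic aryl ether bond O1–C2 of 7 (the ortho-acyl phenoxide is a good leaving group) to a π-allyl palladium phenoxide, β-hydride elimination of a benzylic C3–H gives dienylphenol 8 and a Pd–H species, Pd–H adds back to the terminal CH2 of the diene to form the 1,1-dimethyl-3-aryl π-allyl, and the phenoxide closes on its CMe2 terminus to give 9. The closest known reaction types are the Tsuji–Trost elimination of allylic ethers to 1,3-dienes, the Pd–H (Pd(0)/carboxylic acid) hydroalkoxylation of 1,3-dienes through π-allyl intermediates, and intramolecular Pd-allylic etherification. The pyran is closed by intramolecular O-attack on the tertiary π-allyl terminus in a six-membered allylic etherification (the other terminus would need a four-membered ring), so the five-membered ring grows by the former exocyclic carbon, which becomes C2. No stereocentre is formed and the racemic C2 centre of 7 is erased. The step needs 9 over return to 7 and over the seven-membered 3-methyl-2,5-dihydro-1-benzoxepine isomer: all these allylic ethers should stay in Pd-mediated equilibrium through the same π-allyl manifold while the conjugated chromene is the expected thermodynamic sink, and the silyl ether on O5 leaves only O1 able to close, which fixes the 8-acyl regiochemistry. Aromatisation to a 2-isopropylbenzofuran is not reachable from the π-allyl manifold because no acid strong enough to protonate the alkene is present.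

**Step 6**
Reactants: 9 1-{7-hydroxy-2,2-dimethyl-5-[(triisopropylsilyl)oxy]-2H-chromen-8-yl}-2-methylpropan-1-one
Product: 10 1-(5,7-dihydroxy-2,2-dimethyl-2H-chromen-8-yl)-2-methylpropan-1-one
Conditions: TBAF (1.1 equiv), AcOH (1.1 equiv), THF, 0 °C
Reagents that add atoms: none
Why: Buffered fluoride cleavage of an aryl silyl ether should leave the chromene alkene, the ketone and the phenols untouched.

**Step 7**
Reactants: 10 1-(5,7-dihydroxy-2,2-dimethyl-2H-chromen-8-yl)-2-methylpropan-1-one; 11 N,N-dimethylmethyleneiminium iodide (Eschenmoser's salt)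
Product: 12 1-{6-[(dimethylamino)methyl]-5,7-dihydroxy-2,2-dimethyl-2H-chromen-8-yl}-2-methylpropan-1-one
Conditions: 11 (1.05 equiv), Et3N (1.1 equiv), CH2Cl2, 0 °C to rt
Reagents that add atoms: none
Why: Phenol Mannich reaction with a preformed iminium salt: C6, between two hydroxyls, is the only unsubstituted aromatic carbon.

**Step 8**
Reactants: 13 2-methylbenzene-1,3,5-triol; 2 isobutyryl chloride
Product: 14 1-(2,4,6-trihydroxy-3-methylphenyl)-2-methylpropan-1-one
Conditions: AlCl3 (3.5 equiv), PhNO2/CH2Cl2, 0 to 45 °C; aq. HCl work-up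
Reagents that add atoms: none
Why: Friedel–Crafts acylation as in step 1; both free ring positions of 13 are equivalent.

**Step 9**
Reactants: 14 1-(2,4,6-trihydroxy-3-methylphenyl)-2-methylpropan-1-one; 15 3-methylbut-2-en-1-yl acetate (prenyl acetate)
Product: 16 (4S)-3,5-dihydroxy-4-methyl-4-(3-methylbut-2-en-1-yl)-6-(2-methylpropanoyl)cyclohexa-2,5-dien-1-one
Conditions: Pd2(dba)3·CHCl3 (2.5 mol %), (S,S)-DACH-phenyl bisphosphine ligand N,N′-[(1S,2S)-cyclohexane-1,2-diyl]bis[2-(diphenylphosphino)benzamide] (7.5 mol %), Li2CO3 (1.0 equiv), 15 (1.0 equiv), 1,4-dioxane, rt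
Reagents that add atoms: none
Why: Pd-catalysed asymmetric allylic dearomatisation (Tsuji–Trost allylation of a prochiral phenoxide): the methyl-bearing carbon, the most electron-rich ring carbon, attacks the unsubstituted terminus of the π-prenyl complex inside the chiral pocket of the ligand, which sets the quaternary (S) centre and gives the linear prenyl group.

**Step 10**
Reactants: 12 1-{6-[(dimethylamino)methyl]-5,7-dihydroxy-2,2-dimethyl-2H-chromen-8-yl}-2-methylpropan-1-one; 16 (4S)-3,5-dihydroxy-4-methyl-4-(3-methylbut-2-en-1-yl)-6-(2-methylpropanoyl)cyclohexa-2,5-dien-1-one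
Product: 18 (4S)-2-{[5,7-dihydroxy-2,2-dimethyl-8-(2-methylpropanoyl)-2H-chromen-6-yl]methyl}-3,5-dihydroxy-4-methyl-4-(3-methylbut-2-en-1-yl)-6-(2-methylpropanoyl)cyclohexa-2,5-dien-1-one (CNP0301804.1), via ortho-quinone methide 17 (not isolated)
Conditions: 12 (1.0 equiv), 16 (1.05 equiv), toluene, 90 °C, N2 stream; dilute aq. HCl wash
Reagents that add atoms: none
Why: Thermal retro-Mannich loss of dimethylamine from the ortho-hydroxybenzylamine gives the ortho-quinone methide 17, which is trapped by Michael addition of the single C–H acidic carbon of 16; no homo-dimer can form because neither partner has a second free carbon, and the quaternary stereocentre is not involved.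

**Compound list**

1 | phloroglucinol (benzene-1,3,5-triol) | Oc1cc(O)cc(O)c1 | starting material
2 | isobutyryl chloride | CC(C)C(=O)Cl | starting material
3 | 1-(2,4,6-trihydroxyphenyl)-2-methylpropan-1-one | CC(C)C(=O)c1c(O)cc(O)cc1O | intermediate
4 | 1-{2,6-dihydroxy-4-[(triisopropylsilyl)oxy]phenyl}-2-methylpropan-1-one | CC(C)C(=O)c1c(O)cc(O[Si](C(C)C)(C(C)C)C(C)C)cc1O | intermediate
5 | 1-{2,6-dihydroxy-3-iodo-4-[(triisopropylsilyl)oxy]phenyl}-2-methylpropan-1-one | CC(C)C(=O)c1c(O)cc(O[Si](C(C)C)(C(C)C)C(C)C)c(I)c1O | intermediate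
6 | isoprene (2-methylbuta-1,3-diene) | C=CC(C)=C | starting material
7 | 1-{6-hydroxy-2-(prop-1-en-2-yl)-4-[(triisopropylsilyl)oxy]-2,3-dihydro-1-benzofuran-7-yl}-2-methylpropan-1-one (racemic) | CC(=C)C1Cc2c(O[Si](C(C)C)(C(C)C)C(C)C)cc(O)c(C(=O)C(C)C)c2O1 | intermediate
8 | (E)-1-{2,6-dihydroxy-3-(3-methylbuta-1,3-dien-1-yl)-4-[(triisopropylsilyl)oxy]phenyl}-2-methylpropan-1-one | CC(=C)/C=C/c1c(O[Si](C(C)C)(C(C)C)C(C)C)cc(O)c(C(=O)C(C)C)c1O | intermediate (not isolated)
9 | 1-{7-hydroxy-2,2-dimethyl-5-[(triisopropylsilyl)oxy]-2H-chromen-8-yl}-2-methylpropan-1-one | CC(C)C(=O)c1c(O)cc(O[Si](C(C)C)(C(C)C)C(C)C)c2C=CC(C)(C)Oc12 | intermediate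
10 | 1-(5,7-dihydroxy-2,2-dimethyl-2H-chromen-8-yl)-2-methylpropan-1-one | CC(C)C(=O)c1c(O)cc(O)c2C=CC(C)(C)Oc12 | intermediate
11 | N,N-dimethylmethyleneiminium iodide (Eschenmoser's salt) | C=[N+](C)C.[I-] | starting material
12 | 1-{6-[(dimethylamino)methyl]-5,7-dihydroxy-2,2-dimethyl-2H-chromen-8-yl}-2-methylpropan-1-one | CC(C)C(=O)c1c(O)c(CN(C)C)c(O)c2C=CC(C)(C)Oc12 | intermediate
13 | 2-methylbenzene-1,3,5-triol | Cc1c(O)cc(O)cc1O | starting material
14 | 1-(2,4,6-trihydroxy-3-methylphenyl)-2-methylpropan-1-one | Cc1c(O)cc(O)c(C(=O)C(C)C)c1O | intermediate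
15 | 3-methylbut-2-en-1-yl acetate (prenyl acetate) | CC(C)=CCOC(C)=O | starting material
16 | (4S)-3,5-dihydroxy-4-methyl-4-(3-methylbut-2-en-1-yl)-6-(2-methylpropanoyl)cyclohexa-2,5-dien-1-one | CC(C)=CC[C@@]1(C)C(O)=CC(=O)C(C(=O)C(C)C)=C1O | intermediate
17 | 7-hydroxy-2,2-dimethyl-6-methylidene-8-(2-methylpropanoyl)-2H-chromen-5(6H)-one (ortho-quinone methide) | C=C1C(=O)C2=C(OC(C)(C)C=C2)C(C(=O)C(C)C)=C1O | intermediate (not isolated)
18 | (4S)-2-{[5,7-dihydroxy-2,2-dimethyl-8-(2-methylpropanoyl)-2H-chromen-6-yl]methyl}-3,5-dihydroxy-4-methyl-4-(3-methylbut-2-en-1-yl)-6-(2-methylpropanoyl)cyclohexa-2,5-dien-1-one | CC(C)=CC[C@@]1(C)C(O)=C(Cc2c(O)c3c(c(C(=O)C(C)C)c2O)OC(C)(C)C=C3)C(=O)C(C(=O)C(C)C)=C1O | target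

**Step count and risks**

Total step count: 10. Longest linear sequence: 8 steps (steps 1–7, then step 10).

Steps most likely to fail:

Step 5 (Proposed new method). The π-allyl palladium phenoxide may only collapse back to the five-membered ether instead of undergoing β-hydride elimination, and the free dienylphenol may oligomerise before it is captured again. The fallback closes the pyran directly from an open chain with known chemistry; it sets out from iodide 5 and comes back at 9. Heck coupling of 5 with 2-methylbut-3-en-2-ol (Pd(OAc)2, P(o-tol)3, Et3N, MeCN, 80 °C) should give (E)-1-{2,6-dihydroxy-3-(3-hydroxy-3-methylbut-1-en-1-yl)-4-[(triisopropylsilyl)oxy]phenyl}-2-methylpropan-1-one F1. Acid-catalysed cyclodehydration of this alcohol (PPTS, toluene, 60 °C) through the allylic cation, with closure by the adjacent free hydroxyl, should give 9.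

Step 9. The flat phenoxide may be poorly discriminated in the chiral pocket, allylation may occur at the unsubstituted ring carbon instead of the methyl-bearing one, and the product may be prenylated a second time. The fallback replaces catalysis by resolution; it sets out from 14 and comes back at 16. Alkylation of 14 with prenyl bromide (NaOMe, MeOH, 0 °C) should give racemic 3,5-dihydroxy-4-methyl-4-(3-methylbut-2-en-1-yl)-6-(2-methylpropanoyl)cyclohexa-2,5-dien-1-one F2. The acidic triketone is resolved by crystallisation with 1-phenylethylamine (whichever enantiomer gives the crystalline salt of the (S)-acid) as 1-phenylethylammonium (4S)-3,5-dihydroxy-4-methyl-4-(3-methylbut-2-en-1-yl)-6-(2-methylpropanoyl)cyclohexa-2,5-dien-1-one enolate F3, and dilute aqueous HCl sets 16 free.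

Step 10. The quinone methide may form too slowly, or be consumed by oxygen nucleophiles and by cycloaddition to the alkenes present, so that the cross-coupling stalls. The fallback reverses the polarity of the partners; it sets out from 16 (with 10 as partner) and comes back at 18. Aminomethylation of 16 with 11 (Et3N, CH2Cl2, 0 °C) should give (4S)-2-[(dimethylamino)methyl]-3,5-dihydroxy-4-methyl-4-(3-methylbut-2-en-1-yl)-6-(2-methylpropanoyl)cyclohexa-2,5-dien-1-one F4, used without purification. On warming with 10 (NaOAc, THF, 50 °C) it should lose dimethylamine to the methylene-trione, and the only free aromatic carbon of 10 (C6) should add to it to give 18.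

**Further compounds**

F1 | step 5 | (E)-1-{2,6-dihydroxy-3-(3-hydroxy-3-methylbut-1-en-1-yl)-4-[(triisopropylsilyl)oxy]phenyl}-2-methylpropan-1-one | CC(C)C(=O)c1c(O)cc(O[Si](C(C)C)(C(C)C)C(C)C)c(/C=C/C(C)(C)O)c1O
F2 | step 9 | racemic 3,5-dihydroxy-4-methyl-4-(3-methylbut-2-en-1-yl)-6-(2-methylpropanoyl)cyclohexa-2,5-dien-1-one | CC(C)=CCC1(C)C(O)=CC(=O)C(C(=O)C(C)C)=C1O
F3 | step 9 | 1-phenylethylammonium (4S)-3,5-dihydroxy-4-methyl-4-(3-methylbut-2-en-1-yl)-6-(2-methylpropanoyl)cyclohexa-2,5-dien-1-one enolate (hand of the amine not drawn) | CC(C)=CC[C@@]1(C)C(O)=CC(=O)C(C(=O)C(C)C)=C1[O-].CC([NH3+])c1ccccc1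
F4 | step 10 | (4S)-2-[(dimethylamino)methyl]-3,5-dihydroxy-4-methyl-4-(3-methylbut-2-en-1-yl)-6-(2-methylpropanoyl)cyclohexa-2,5-dien-1-one | CC(C)=CC[C@@]1(C)C(O)=C(CN(C)C)C(=O)C(C(=O)C(C)C)=C1O
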